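**Retrosynthetic overview**

1. Sarmentosumin B (19) comes from flavanone 17 by desilylation and hydrogenolysis of four benzyl ethers.
2. Ring C of 17 is closed last, at C2–C3, by an enantioselective ring contraction of the eight-membered benzylidene acetal 15: the silyl enol ether carbon C3 (on C4, attached to C4a) adds to the O1=C2 oxocarbenium ion formed when the acetal opens.
3. Enabling feature: the 2-hydroxybenzyl group on C8 places the ring D phenol oxygen in a 2,2'-methylenebisphenol relation to O1 (O1–C8a–C8–CH2–C–C–O), so C2 can bridge both oxygens in a 12H-dibenzo[d,g][1,3]dioxocin, while the acetyl group on C4a is ortho to O1. The tether also decides which ring A oxygen becomes O1 (C6 versus C8 pattern) and releases the ring D phenol when it is cut.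
4. Acetal 14 comes from benzaldehyde dimethyl acetal and triol 12, which comes from two successive Friedel–Crafts benzylations of 4-O-benzyl phloroacetophenone 9 (chain alcohol 7 first, then 2-hydroxybenzyl alcohol).
5. Chain alcohol 7 (rings E, F, G) comes from two benzyl–aryl Suzuki couplings of boronic acid 2. Ring order: aromatic rings A, B, D, E, F, G are bought in; the temporary eight-membered acetal ring forms in step 9; ring C forms in step 11.

Key step: step 11

**Remarks on the chemistry.** Compounds 1, 2, 8, 11 and 13 are taken as catalogue materials. Acetals 14 and 15 have a stereogenic acetal carbon and are used as racemates; this centre is erased in step 11. The sense of induction of the chiral catalyst in step 11 cannot be predicted with certainty; both antipodes of the catalyst are accessible and the one that delivers the (S)-flavanone is to be used.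

**Route**

Step 1
Reactants: 1 2-(benzyloxy)benzyl bromide; 2 [4-(benzyloxy)-3-formylphenyl]boronic acid
Product: 3 2-(benzyloxy)-5-[2-(benzyloxy)benzyl]benzaldehyde
Conditions: PdCl2(dppf) (3 mol %), K2CO3, THF/H2O, 70 °C
Reagents that add atoms: none
Why: Suzuki–Miyaura sp3–sp2 coupling of a benzylic bromide with an arylboronic acid should give the diarylmethane (rings F and G), the aldehyde and benzyl ethers being inert.

Step 2
Reactants: 3 2-(benzyloxy)-5-[2-(benzyloxy)benzyl]benzaldehyde
Product: 4 {2-(benzyloxy)-5-[2-(benzyloxy)benzyl]phenyl}methanol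
Conditions: NaBH4, THF/MeOH, 0 °C
Reagents that add atoms: none
Why: Borohydride reduction of an aryl aldehyde to the benzylic alcohol is chemoselective in the presence of benzyl ethers.

Step 3
Reactants: 4 {2-(benzyloxy)-5-[2-(benzyloxy)benzyl]phenyl}methanol
Product: 5 1-(benzyloxy)-4-[2-(benzyloxy)benzyl]-2-(bromomethyl)benzene
Conditions: PBr3, CH2Cl2, 0 °C
Reagents that add atoms: phosphorus tribromide, BrP(Br)Br
Why: Bromination of a benzylic alcohol with PBr3 (displacement of the alkoxyphosphorus intermediate by bromide) should give the bromide, a close analogue of stable compound 1.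

Step 4
Reactants: 5 1-(benzyloxy)-4-[2-(benzyloxy)benzyl]-2-(bromomethyl)benzene; 2 [4-(benzyloxy)-3-formylphenyl]boronic acid
Product: 6 2-(benzyloxy)-5-{2-(benzyloxy)-5-[2-(benzyloxy)benzyl]benzyl}benzaldehyde
Conditions: PdCl2(dppf) (3 mol %), K2CO3, THF/H2O, 70 °C
Reagents that add atoms: none
Why: A second Suzuki–Miyaura benzyl–aryl coupling with the same boronic acid adds ring E with the required ortho/para pattern.

Step 5
Reactants: 6 2-(benzyloxy)-5-{2-(benzyloxy)-5-[2-(benzyloxy)benzyl]benzyl}benzaldehyde
Product: 7 (2-(benzyloxy)-5-{2-(benzyloxy)-5-[2-(benzyloxy)benzyl]benzyl}phenyl)methanol (chain alcohol, rings E, F, G)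
Conditions: NaBH4, THF/MeOH, 0 °C
Reagents that add atoms: none
Why: Borohydride reduction of the aryl aldehyde gives the benzylic alcohol needed as the Friedel–Crafts electrophile.

Step 6
Reactants: 8 2,4,6-trihydroxyacetophenone
Product: 9 1-[4-(benzyloxy)-2,6-dihydroxyphenyl]ethan-1-one
Conditions: BnBr (1.0 equiv), K2CO3 (1.0 equiv), DMF, 0 °C to rt
Reagents that add atoms: benzyl bromide, BrCc1ccccc1
Why: Williamson etherification should occur at the 4-OH, which is the most acidic and the only hydroxyl not hydrogen-bonded to the acetyl group.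

Step 7
Reactants: 9 1-[4-(benzyloxy)-2,6-dihydroxyphenyl]ethan-1-one; 7 chain alcohol
Product: 10 1-[4-(benzyloxy)-2,6-dihydroxy-3-(2-(benzyloxy)-5-{2-(benzyloxy)-5-[2-(benzyloxy)benzyl]benzyl}benzyl)phenyl]ethan-1-one
Conditions: BF3·OEt2 (0.3 equiv), 1,4-dioxane, rt; 7 added slowly to an excess of 9 (3 equiv in the flask, the surplus recovered)
Reagents that add atoms: none
Why: Friedel–Crafts benzylation, in which the Lewis acid ionises the o-alkoxybenzylic alcohol with loss of its hydroxyl group as water and the cation attacks one of the two equivalent positions of the phloroglucinol-type ring A; the excess of 9 should suppress double alkylation.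

Step 8
Reactants: 10 mono-C-benzylated acetophenone; 11 2-hydroxybenzyl alcohol
Product: 12 1-[4-(benzyloxy)-2,6-dihydroxy-3-(2-(benzyloxy)-5-{2-(benzyloxy)-5-[2-(benzyloxy)benzyl]benzyl}benzyl)-5-(2-hydroxybenzyl)phenyl]ethan-1-one
Conditions: BF3·OEt2 (0.5 equiv), 1,4-dioxane, rt; 11 used in slight excess (1.3 equiv)
Reagents that add atoms: none
Why: Friedel–Crafts (o-quinone methide type) hydroxybenzylation, with loss of the benzylic hydroxyl group of 11 as water, can only occur at the single remaining ring A position, which is far more nucleophilic than the benzyloxyarene rings E, F and G.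

Step 9
Reactants: 12 triol; 13 benzaldehyde dimethyl acetal
Product: 14 racemic 1-[1-(benzyloxy)-3-hydroxy-6-phenyl-2-(2-(benzyloxy)-5-{2-(benzyloxy)-5-[2-(benzyloxy)benzyl]benzyl}benzyl)-12H-dibenzo[d,g][1,3]dioxocin-4-yl]ethan-1-one
Conditions: CSA (10 mol %), toluene, 60 °C, 5 Å MS; 13 used in excess (2 equiv)
Reagents that add atoms: none
Why: Acid-catalysed transacetalisation, driven by removal of methanol, should close the eight-membered dibenzodioxocin typical of 2,2'-methylenebisphenols; only the ring D phenol and its neighbouring ring A hydroxyl can form a cyclic acetal because the other flanking oxygen is benzylated, and the new acetal centre forms as a racemate that is erased in step 11.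

Step 10
Reactants: 14 dioxocin ketone
Product: 15 racemic bis-silyl compound: the tert-butyldimethylsilyl enol ether (C(OTBS)=CH2 in place of the acetyl group) and aryl tert-butyldimethylsilyl ether (at the 3-hydroxyl) of 14
Conditions: TBSOTf (2.5 equiv), Et3N (4 equiv), CH2Cl2, 0 °C
Reagents that add atoms: tert-butyldimethylsilyl trifluoromethanesulfonate, CC(C)(C)[Si](C)(C)OS(=O)(=O)C(F)(F)F
Why: Soft enolisation and silylation of an aryl methyl ketone, with concurrent silylation of the remaining phenol, should proceed under amine-buffered conditions that leave the diaryl acetal intact.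

Step 11
Reactants: 15 racemic silyl enol ether acetal
Product: 17 (S)-7-(benzyloxy)-5-(tert-butyldimethylsilyloxy)-8-[2-(tert-butyldimethylsilyloxy)benzyl]-6-(2-(benzyloxy)-5-{2-(benzyloxy)-5-[2-(benzyloxy)benzyl]benzyl}benzyl)-2-phenylchroman-4-one, via ring-opened oxocarbenium ion 16 (not isolated)
Conditions: chiral IDPi acid (BINOL-derived N-triflyl imidodiphosphorimidate with 3,3'-aryl groups, antipode giving (S), 3 mol %), toluene, 4 Å MS, –60 °C; Et3N quench
Reagents that add atoms: none
Why: Proposed new method: the silylated catalyst (formed from the IDPi acid and a trace of 15) silylates the ring D acetal oxygen, the C2–O(ring D) bond ionises to the O1=C2 oxocarbenium ion 16 held as a contact ion pair with the confined chiral anion, and the tethered silyl enol ether adds through C3 to C2 and returns the silyl cation to the anion, so the net change is an isomerisation with silyl transfer from the enol oxygen to the ring D oxygen. The closest known reaction types are intermolecular enantioselective Mukaiyama aldol-type additions of enol silanes to acetal-derived oxocarbenium ions under silylium counteranion-directed catalysis, and the C–C bond-forming half of the Petasis–Ferrier rearrangement. Ring C closes in a 6-(enolendo)-endo-trig mode while the eight-membered acetal ring opens, a ring contraction from eight to six. The C2 stereocentre is set by the chiral anion, which shields one face of the planar oxocarbenium ion; because the racemic acetal centre of 15 is erased on ionisation the step is enantioconvergent. The step needs ionisation with the ring D oxygen as leaving group and not O1, which is secured because acetal opening is reversible and only the O1-bound cation has the enol carbon within reach of a six-membered closure; it also needs the benzyl ethers to stay intact, which is expected at low temperature.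

Step 12
Reactants: 17 bis-silyl flavanone
Product: 18 (S)-7-(benzyloxy)-5-hydroxy-8-(2-hydroxybenzyl)-6-(2-(benzyloxy)-5-{2-(benzyloxy)-5-[2-(benzyloxy)benzyl]benzyl}benzyl)-2-phenylchroman-4-one
Conditions: HF·pyridine, THF/pyridine, 0 °C to rt
Reagents that add atoms: none
Why: Fluoride-mediated cleavage of aryl silyl ethers under mildly acidic conditions should avoid the base-induced ring opening that racemises 5-hydroxyflavanones.

Step 13
Reactants: 18 tetrabenzyl ether
Product: 19 sarmentosumin B, (2S)-5,7-dihydroxy-6-{2-hydroxy-5-[2-hydroxy-5-(2-hydroxybenzyl)benzyl]benzyl}-8-(2-hydroxybenzyl)-2-phenylchroman-4-one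
Conditions: H2 (1 atm), Pd/C (10 wt % Pd), EtOAc/MeOH, rt, stopped after uptake of 4 equiv
Reagents that add atoms: none
Why: Catalytic hydrogenolysis of aryl benzyl ethers under neutral conditions should free the four phenols without touching the C2 stereocentre or the chelated aryl ketone.

**Compound list**

1 | 2-(benzyloxy)benzyl bromide | BrCc1ccccc1OCc1ccccc1 | starting material
2 | [4-(benzyloxy)-3-formylphenyl]boronic acid | OB(O)c1ccc(OCc2ccccc2)c(C=O)c1 | starting material
3 | 2-(benzyloxy)-5-[2-(benzyloxy)benzyl]benzaldehyde | O=Cc1cc(Cc2ccccc2OCc2ccccc2)ccc1OCc1ccccc1 | intermediate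
4 | {2-(benzyloxy)-5-[2-(benzyloxy)benzyl]phenyl}methanol | OCc1cc(Cc2ccccc2OCc2ccccc2)ccc1OCc1ccccc1 | intermediate
5 | 1-(benzyloxy)-4-[2-(benzyloxy)benzyl]-2-(bromomethyl)benzene | BrCc1cc(Cc2ccccc2OCc2ccccc2)ccc1OCc1ccccc1 | intermediate
6 | 2-(benzyloxy)-5-{2-(benzyloxy)-5-[2-(benzyloxy)benzyl]benzyl}benzaldehyde | O=Cc1cc(Cc2cc(Cc3ccccc3OCc3ccccc3)ccc2OCc2ccccc2)ccc1OCc1ccccc1 | intermediate
7 | (2-(benzyloxy)-5-{2-(benzyloxy)-5-[2-(benzyloxy)benzyl]benzyl}phenyl)methanol (chain alcohol) | OCc1cc(Cc2cc(Cc3ccccc3OCc3ccccc3)ccc2OCc2ccccc2)ccc1OCc1ccccc1 | intermediate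
8 | 2,4,6-trihydroxyacetophenone | CC(=O)c1c(O)cc(O)cc1O | starting material
9 | 1-[4-(benzyloxy)-2,6-dihydroxyphenyl]ethan-1-one | CC(=O)c1c(O)cc(OCc2ccccc2)cc1O | intermediate
10 | 1-[4-(benzyloxy)-2,6-dihydroxy-3-(chain benzyl)phenyl]ethan-1-one (chain benzyl = CH2 group of 7) | CC(=O)c1c(O)cc(OCc2ccccc2)c(Cc3cc(Cc4cc(Cc5ccccc5OCc5ccccc5)ccc4OCc4ccccc4)ccc3OCc3ccccc3)c1O | intermediate
11 | 2-hydroxybenzyl alcohol | OCc1ccccc1O | starting material
12 | 1-[4-(benzyloxy)-2,6-dihydroxy-3-(chain benzyl)-5-(2-hydroxybenzyl)phenyl]ethan-1-one | CC(=O)c1c(O)c(Cc2ccccc2O)c(OCc2ccccc2)c(Cc3cc(Cc4cc(Cc5ccccc5OCc5ccccc5)ccc4OCc4ccccc4)ccc3OCc3ccccc3)c1O | intermediate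
13 | benzaldehyde dimethyl acetal | COC(OC)c1ccccc1 | starting material
14 | racemic 1-[1-(benzyloxy)-3-hydroxy-6-phenyl-2-(chain benzyl)-12H-dibenzo[d,g][1,3]dioxocin-4-yl]ethan-1-one | CC(=O)c1c(O)c(Cc3cc(Cc4cc(Cc5ccccc5OCc5ccccc5)ccc4OCc4ccccc4)ccc3OCc3ccccc3)c(OCc3ccccc3)c2c1OC(c1ccccc1)Oc1ccccc1C2 | intermediate
15 | racemic bis-TBS derivative of 14 (silyl enol ether at the acetyl group, silyl ether at the 3-hydroxyl) | C=C(O[Si](C)(C)C(C)(C)C)c1c(O[Si](C)(C)C(C)(C)C)c(Cc3cc(Cc4cc(Cc5ccccc5OCc5ccccc5)ccc4OCc4ccccc4)ccc3OCc3ccccc3)c(OCc3ccccc3)c2c1OC(c1ccccc1)Oc1ccccc1C2 | intermediate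
16 | ring-opened O1=C2 oxocarbenium ion (cation of the ion pair with the catalyst anion; ring D oxygen silylated) | C=C(O[Si](C)(C)C(C)(C)C)c1c(O[Si](C)(C)C(C)(C)C)c(Cc3cc(Cc4cc(Cc5ccccc5OCc5ccccc5)ccc4OCc4ccccc4)ccc3OCc3ccccc3)c(OCc3ccccc3)c(Cc2ccccc2O[Si](C)(C)C(C)(C)C)c1[O+]=Cc1ccccc1 | intermediate (not isolated)
17 | (S)-7-(benzyloxy)-5-(TBS-oxy)-8-[2-(TBS-oxy)benzyl]-6-(chain benzyl)-2-phenylchroman-4-one | O=C1C[C@@H](c2ccccc2)Oc2c(Cc3ccccc3O[Si](C)(C)C(C)(C)C)c(OCc3ccccc3)c(Cc3cc(Cc4cc(Cc5ccccc5OCc5ccccc5)ccc4OCc4ccccc4)ccc3OCc3ccccc3)c(O[Si](C)(C)C(C)(C)C)c21 | intermediate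
18 | (S)-7-(benzyloxy)-5-hydroxy-8-(2-hydroxybenzyl)-6-(chain benzyl)-2-phenylchroman-4-one | O=C1C[C@@H](c2ccccc2)Oc2c(Cc3ccccc3O)c(OCc3ccccc3)c(Cc3cc(Cc4cc(Cc5ccccc5OCc5ccccc5)ccc4OCc4ccccc4)ccc3OCc3ccccc3)c(O)c21 | intermediate
19 | sarmentosumin B | O=C1C[C@@H](c2ccccc2)Oc2c(Cc3ccccc3O)c(O)c(Cc3cc(Cc4cc(Cc5ccccc5O)ccc4O)ccc3O)c(O)c21 | target

**Step count**

Total: 13 steps. Longest linear sequence: 12 steps (steps 1–5, then 7–13); step 6 is a one-step branch.

**Steps most likely to fail**

Step 11. The ion pair may give poor facial discrimination, an uncatalysed or loosely paired background pathway may erode selectivity, or the enol ether may be protodesilylated before it cyclises. The fallback sets out from 15 and uses the same ring contraction without asymmetric induction: catalytic TMSOTf in CH2Cl2 at –78 °C (Lewis acid-mediated addition of an enol silane to an acetal-derived oxocarbenium ion, established chemistry) should give the racemic bis-silyl flavanone F1. Its enantiomers are then separated by preparative HPLC on a polysaccharide chiral stationary phase, and the (S)-enantiomer is 17, where the route is rejoined. The (R)-enantiomer can be racemised with DBU through reversible retro-oxa-Michael ring opening and recycled.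

Step 9. Ring closure to the eight-membered acetal at the hindered, hydrogen-bonded ring A hydroxyl may stall at open mixed acetals or oligomers, or the acid may start an aldol-type condensation between the acetyl group and the benzaldehyde unit. The fallback sets out from 12 and replaces reversible acid-catalysed acetal exchange by an irreversible double Williamson alkylation: α,α-dibromotoluene and Cs2CO3 in DMF at 50 °C, with no acid and hence no enol or oxocarbenium leakage. It returns directly at 14 and makes no new compound.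

Step 7. The benzylic cation may alkylate ring A twice, alkylate oxygen, or attack the electron-rich rings of a second molecule of 7. The fallback replaces electrophilic substitution by cross-coupling. It sets out from 9, which is mono-iodinated at one of its two equivalent positions (NIS, MeCN, 0 °C) to the aryl iodide F2. In parallel, 7 is converted with PBr3 into the chain bromide F3 and then by Miyaura borylation (B2pin2, PdCl2(dppf), KOAc, dioxane) into the benzylic pinacol boronate F4. Suzuki–Miyaura coupling of F2 with F4 (PdCl2(dppf), K3PO4, dioxane/H2O) returns to the route at 10.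

**Further compounds**

F1 | step 11 | racemic 7-(benzyloxy)-5-(TBS-oxy)-8-[2-(TBS-oxy)benzyl]-6-(chain benzyl)-2-phenylchroman-4-one | O=C1CC(c2ccccc2)Oc2c(Cc3ccccc3O[Si](C)(C)C(C)(C)C)c(OCc3ccccc3)c(Cc3cc(Cc4cc(Cc5ccccc5OCc5ccccc5)ccc4OCc4ccccc4)ccc3OCc3ccccc3)c(O[Si](C)(C)C(C)(C)C)c21
F0 | step 9 | none | none
F2 | step 7 | 1-[4-(benzyloxy)-2,6-dihydroxy-3-iodophenyl]ethan-1-one | CC(=O)c1c(O)cc(OCc2ccccc2)c(I)c1O
F3 | step 7 | 1-(benzyloxy)-4-{2-(benzyloxy)-5-[2-(benzyloxy)benzyl]benzyl}-2-(bromomethyl)benzene | BrCc1cc(Cc2cc(Cc3ccccc3OCc3ccccc3)ccc2OCc2ccccc2)ccc1OCc1ccccc1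
F4 | step 7 | 2-(2-(benzyloxy)-5-{2-(benzyloxy)-5-[2-(benzyloxy)benzyl]benzyl}benzyl)-4,4,5,5-tetramethyl-1,3,2-dioxaborolane | CC1(C)OB(Cc2cc(Cc3cc(Cc4ccccc4OCc4ccccc4)ccc3OCc3ccccc3)ccc2OCc2ccccc2)OC1(C)C
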